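## The problem

Arteminorin C is a 3,3'-bicoumarin in which a 7-hydroxy-6,8-dimethoxycoumarin (unprimed locants) is joined through C3 to C3' of a 6,7-dihydroxycoumarin (primed locants). The link is a single bond between two fully substituted, electron-poor alkene carbons, each α to a lactone carbonyl, so it must be made either by cross-coupling or by building one ring onto a substituent of the other. The molecule is flat and achiral; stereocentres that appear on the way (C4a' and C8a' in this plan) are transient, and only their relative configuration, fixed by mechanism, has any meaning. The real task is the oxygen pattern: O6 and O8 are methylated while O7, O6' and O7' are free, so the free oxygens must be placed without selective demethylation and carried in a masked form that comes off without harming the methyl ethers. Both lactones open with hydroxide or alkoxide and C4 and C4' are Michael acceptors, which argues for neutral or buffered conditions late in the route, and the free catechol and the 2,6-dimethoxyphenol are easily oxidised and cannot be exposed before the last step. The single aromatic C–H of the trioxygenated ring (C5–H, ortho to the 6-methoxy and para to the 8-methoxy group) is a ready site for electrophilic substitution, which makes C3 halogenation of a preformed coumarin unreliable. The enabling feature is the local twofold symmetry of the benzo ring of the primed half about the axis through the midpoints of the C4a'–C8a' and C6'–C7' bonds: C5', C6', C7' and C8' with their two oxygens map onto a symmetric 2,3-dioxygenated buta-1,3-diene, and C4a'–C8a' maps onto the 5,6-double bond of a monocyclic 2-pyranone that already holds the lactone and the C3–C3' bond.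

## Retrosynthesis

**17 ⇒ 16 (three O–Si bonds).** Target 17 is traced back to its tris(silyl ether) 16. All three phenols are carried as silyl ethers: triisopropylsilyl on O7, tert-butyldimethylsilyl on O6' and O7'. A benzyl ether on O7 would need a separate hydrogenolysis over palladium next to two conjugated lactone double bonds; one fluoride step avoids this. 16 is no simpler in skeleton, but it is non-phenolic and oxidation-proof. The forward step only has to be a buffered fluoride cleavage that spares lactones and methyl ethers.

**16 ⇒ 14 (four C–H bonds, via 15).** The catechol ring of 16 is taken back to the cis-fused tetrahydrocoumarin 14 by adding hydrogen at C4a', C5', C8' and C8a', with the dihydro diene 15 on the way. This trades an arene for a cyclohexene carrying an enediol bis(silyl ether), the retron of a Diels–Alder reaction. The forward step must remove two molecules of hydrogen without freeing either oxygen. The tert-butyldimethylsilyl groups are chosen over trimethylsilyl for this reason: loss of silyl during oxidation would unveil a ketone β to the lactone oxygen (inviting β-elimination) or a free catechol (inviting over-oxidation).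

**14 ⇒ 11 + 13 (C4a'–C5' and C8'–C8a').** The retro-Diels–Alder cut removes the whole carbocycle of the primed half, leaving the monocyclic pyranone 11 and the symmetric diene 13. The neighbouring cut, closing the primed lactone by condensation onto a preformed catechol aldehyde, is more conventional but needs a separately protected tetrasubstituted benzene. The cycloaddition instead puts both oxygens in place from a four-carbon diketone, with no regiochemistry and no electrophilic substitution. The forward reaction asks the pyranone C5=C6 bond to behave as a 2π component, which is the demanding part of the plan.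

**11 ⇒ 8 + 10 (C3–C3' bond).** The inter-ring bond is cut to the 3-bromocoumarin 8 and the 3-stannylpyranone 10, to be joined by Stille coupling. Annulating the pyranone onto an acetic ester side chain at C3 with a malondialdehyde equivalent would avoid tin, but the condensation of a mono-ester methylene of this kind is less secure than a cross-coupling of two known partner types. The forward step must be neutral and fluoride-free so that the aryl silyl ether survives.

**10 ⇒ 9 (C–Sn) and 13 ⇒ 12 (two O–Si).** The stannane 10 comes from the purchasable bromide 9 by palladium-catalysed stannylation. The diene 13 comes from butane-2,3-dione 12 by double enol silylation. Both are one-step preparations.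

**8 ⇒ 6 (C3=C4 and O1–C2).** The coumarin ring is opened to the salicylaldehyde 6 and a brominated two-carbon ylide; the open-chain bromoacrylate 7 lies between them. Bringing bromine in on the ylide carbon is preferred to brominating a finished coumarin, where C5–H would compete with C3. The forward step is an olefination followed by lactonisation.

**6 ⇒ 5 ⇒ 2 ⇒ 1 (formyl C–C, aryl C–O, O–Si).** Aldehyde 6 is cut at the formyl carbon to phenol 5, whose hydroxyl has a single free ortho position. Phenol 5 is cut at its C–O bond to the silyl ether 2 through aryllithium 3 and boronate 4, since the methoxy groups of 2 direct metalation to the only ortho C–H. Silyl ether 2 is the protected form of syringol 1, which supplies the 2,6-dimethoxyphenol pattern with the central oxygen already distinguished from its methylated neighbours.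

## Roads not taken

**Alternative 1:** The unprimed pyranone is cut at C4–C4a and O1–C2. In the forward sense a strong sulfonic acid condenses 2,4-dimethoxybenzene-1,3-diol A2 with the formylacetate ethyl 2-[6,7-bis(benzyloxy)-2-oxo-2H-chromen-3-yl]-3-oxopropanoate A3 in a Pechmann-type annulation. The product of this key step is 6',7'-di-O-benzyl arteminorin C A1.
- Merits: A1 is already aromatic and carries O7 free, so a single hydrogenolysis of A1 reaches the target. In these respects this road is better than the chosen plan, which needs a dehydrogenation after its key step.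
- Weak points: A2 has two unlike free positions and only attack at C6 (ortho to one hydroxyl, para to the other) can lactonise. The benzyl ethers of A3 must survive a medium that cleaves benzyl aryl ethers and re-alkylates electron-rich rings. An α-aryl formylacetate such as A3 is prone to deformylation, and A2 is air-sensitive.
- Comparison: the chosen plan sets against the shorter endgame from A1 a neutral key step, a symmetric partner (13) that removes the regiochemical question, and the absence of acid-labile groups at the decisive stage.

**Alternative 2:** The primed lactone is cut at O1'–C8a' and O1'–C2'. A peroxy acid inserts oxygen into the indanone 5,6-bis(benzyloxy)-2-[7-(benzyloxy)-6,8-dimethoxy-2-oxo-2H-chromen-3-yl]indan-1-one A5 with migration of the electron-rich aryl carbon. The product of this key step is 3',4'-dihydro-7,6',7'-tri-O-benzyl arteminorin C A4.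
- Merits: the migratory preference in A5 is well founded, and the reaction type is better precedented than a pyranone serving as dienophile. Only two hydrogens have to be removed from A4 afterwards, against four in the chosen plan.
- Weak points: A5 must first be assembled, by α-arylation of an enolisable ketone with a base-sensitive halocoumarin. A strongly electrophilic peracid can hydroxylate the trioxygenated arene. A4 still needs dehydrogenation and then hydrogenolysis of three benzyl ethers.
- Comparison: the chosen plan sets against the firmer precedent its much simpler partners (11 and 13 against the indanone A5, which carries the whole catechol), the absence of a peracid next to electron-rich rings, and a one-step deprotection.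

**Alternative 3:** The primed pyranone is cut at four bonds (C8a'–O1', C4a'–C4', C3'–C4', O1'–C2'). Fluoride releases a symmetric aryne from 4,5-bis(benzyloxy)-2-(trimethylsilyl)phenyl trifluoromethanesulfonate A7, and this aryne inserts into the carbonyl of N,N-dimethylformamide A9. The resulting ortho-quinone methide is trapped by the enolate of methyl [7-(benzyloxy)-6,8-dimethoxy-2-oxo-2H-chromen-3-yl]acetate A8. The product of this key step is 7,6',7'-tri-O-benzyl arteminorin C A6.
- Merits: this is the most convergent of all. Four bonds form in one step at the aromatic oxidation level, the aryne from A7 is symmetric, the one-carbon unit A9 is a bulk solvent, and one hydrogenolysis of A6 finishes the synthesis. In bond economy and in avoiding any oxidation it is better than the chosen plan.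
- Weak points: the known trapping partners are more acidic than a mono-ester such as A8, whose enolate needs a base that sits badly with fluoride, with A9 as the medium and with a coumarin lactone. The enolate of A8 can also arylate directly on the aryne. A7 takes several steps to prepare.
- Comparison: the chosen plan sets against the convergence of the road to A6 two partners (10 and 13) that are each one step from purchasable material and a key step run without base or fluoride. It concedes that its own key step is no better precedented.

Key step: step 8

Assumption: 3-bromo-2H-pyran-2-one (9), hexamethylditin and butane-2,3-dione (12) are taken as purchasable.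

## Route

Step 1
Reactants: 1 2,6-dimethoxyphenol (syringol)
Product: 2 1,3-dimethoxy-2-[(triisopropylsilyl)oxy]benzene
Conditions: TIPSCl, imidazole, DMF, 60 °C
Reagents that add atoms: chlorotriisopropylsilane CC(C)[Si](Cl)(C(C)C)C(C)C
Why: O-silylation of a hindered phenol through the silylimidazolium; the triisopropylsilyl ether withstands organolithium, peroxide and palladium steps and leaves with the other silyl groups at the end.

Step 2
Reactants: 2 1,3-dimethoxy-2-[(triisopropylsilyl)oxy]benzene
Product: 5 2,4-dimethoxy-3-[(triisopropylsilyl)oxy]phenol, via aryllithium 3 (not isolated), via arylboronate 4 (not isolated)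
Conditions: n-BuLi, TMEDA, THF, 0 °C; B(OMe)3, −78 °C → rt; then AcOH, 30% H2O2, 0 °C → rt
Reagents that add atoms: hydrogen peroxide OO
Why: Directed ortho-metalation by the methoxy groups at the only ortho C–H (C4 and C6 are equivalent), borylation, and peroxide-induced boron-to-oxygen aryl shift; the silyloxy group has no free ortho position, so anionic silyl migration is not expected, and the acidic oxidation spares the aryl silyl ether.

Step 3
Reactants: 5 2,4-dimethoxy-3-[(triisopropylsilyl)oxy]phenol
Product: 6 2-hydroxy-3,5-dimethoxy-4-[(triisopropylsilyl)oxy]benzaldehyde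
Conditions: MgCl2, Et3N, (CH2O)n, MeCN, reflux
Reagents that add atoms: formaldehyde (as paraformaldehyde) C=O
Why: Magnesium-mediated ortho-formylation (Casnati–Skattebøl type); the magnesium phenoxide delivers formaldehyde to the only free position ortho to the hydroxyl and a second formaldehyde oxidises the benzylic alkoxide to the aldehyde.

Step 4
Reactants: 6 2-hydroxy-3,5-dimethoxy-4-[(triisopropylsilyl)oxy]benzaldehyde
Product: 8 3-bromo-6,8-dimethoxy-7-[(triisopropylsilyl)oxy]-2H-chromen-2-one, via bromoacrylate ester 7 (not isolated)
Conditions: Ph3P=CHCO2Et, NBS, CH2Cl2, −20 °C; then 6, K2CO3, rt; then PhMe, 110 °C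
Reagents that add atoms: ethyl (triphenylphosphoranylidene)acetate CCOC(=O)C=P(c1ccccc1)(c1ccccc1)c1ccccc1; N-bromosuccinimide O=C1CCC(=O)N1Br
Why: Wittig olefination with a stabilised α-bromo ylide made in the flask, then lactonisation of the phenol onto the ester; the isomer of 7 with aryl and ester cis closes at once and heating feeds the other isomer in, while bromine arrives on the ylide carbon so that C5–H never meets an electrophilic brominating agent.

Step 5
Reactants: 9 3-bromo-2H-pyran-2-one
Product: 10 3-(trimethylstannyl)-2H-pyran-2-one
Conditions: Me3SnSnMe3, Pd(PPh3)4, THF, reflux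
Reagents that add atoms: hexamethylditin C[Sn](C)(C)[Sn](C)(C)C
Why: Palladium-catalysed stannylation of an alkenyl bromide with a distannane (oxidative addition to zerovalent palladium, Sn–Sn transmetalation, reductive elimination), a known transformation of this bromopyranone.

Step 6
Reactants: 8 3-bromo-6,8-dimethoxy-7-[(triisopropylsilyl)oxy]-2H-chromen-2-one; 10 3-(trimethylstannyl)-2H-pyran-2-one
Product: 11 3-{6,8-dimethoxy-2-oxo-7-[(triisopropylsilyl)oxy]-2H-chromen-3-yl}-2H-pyran-2-one
Conditions: Pd(PPh3)4, CuI, DMF, 70 °C
Reagents that add atoms: none
Why: Stille coupling; oxidative addition into the activated C3–Br bond of 8, CuI-assisted transmetalation of the alkenylstannane and reductive elimination form the inter-ring bond under neutral, fluoride-free conditions that spare the aryl silyl ether and both lactones.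

Step 7
Reactants: 12 butane-2,3-dione
Product: 13 2,3-bis[(tert-butyldimethylsilyl)oxy]buta-1,3-diene
Conditions: TBSOTf, Et3N, CH2Cl2, 0 °C → rt
Reagents that add atoms: tert-butyldimethylsilyl trifluoromethanesulfonate CC(C)(C)[Si](C)(C)OS(=O)(=O)C(F)(F)F
Why: Double enol silylation of a 1,2-diketone by soft enolisation; each carbonyl can enolise only toward its methyl group, so the 2,3-bis(silyloxy)diene is the only possible product.

Step 8
Reactants: 11 3-{6,8-dimethoxy-2-oxo-7-[(triisopropylsilyl)oxy]-2H-chromen-3-yl}-2H-pyran-2-one; 13 2,3-bis[(tert-butyldimethylsilyl)oxy]buta-1,3-diene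
Product: 14 rac-(4aS,8aS)-6,7-bis[(tert-butyldimethylsilyl)oxy]-3-{6,8-dimethoxy-2-oxo-7-[(triisopropylsilyl)oxy]-2H-chromen-3-yl}-4a,5,8,8a-tetrahydro-2H-chromen-2-one (cis ring fusion)
Conditions: 13 (4 equiv), BHT (cat.), CH2Cl2, 12 kbar, 45 °C
Reagents that add atoms: none
Why: Proposed new method: a normal-electron-demand Diels–Alder reaction in which the 5,6-double bond of pyranone 11 is the 2π component; the closest known reaction type is the addition of 1,3-dienes to the 5,6-double bond of 2-pyranones bearing an acyl or alkoxycarbonyl group at C3 or C5, followed by dehydrogenation. The HOMO of the electron-rich diene 13 meets the LUMO of the dienyl lactone, which has a large coefficient at C6 (the δ-carbon, vinylogous to the lactone carbonyl) and is lowered further by the electron-poor coumarinyl group at C3, so bonding should be concerted but asynchronous with C8'–C8a' leading. The six-membered carbocycle closes by intermolecular [4+2] annulation onto the existing ring, both new bonds (C4a'–C5' and C8'–C8a') forming suprafacially on the cis ring alkene. The two new stereocentres C4a' and C8a' are therefore cis by mechanism and racemic, and since step 9 erases both, nothing further has to control them; the diene has no terminal substituents and is twofold symmetric, so neither endo/exo nor regiochemical issues arise. The step needs periselectivity and site selectivity: the pyranone must not react as a 4π component across C3 and C6, and neither the pyranone C3=C4 nor the coumarin C3=C4 bond may compete. The substrate secures this because C3 carries the coumarinyl group, so diene-mode bonding there would build a congested quaternary centre and break the conjugation between the rings, and because the only 2π partner for that mode is a hindered 1,1-disubstituted silyl enol ether; C5=C6 is the sole unhindered disubstituted acceptor alkene, the two competing bonds being trisubstituted and flanking the inter-ring bond. High pressure at moderate temperature accelerates the bimolecular cycloaddition while staying below temperatures at which a bridged diene-mode adduct would lose carbon dioxide irreversibly or the silyl enol ethers would suffer.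

Step 9
Reactants: 14 rac-(4aS,8aS)-6,7-bis[(tert-butyldimethylsilyl)oxy]-3-{6,8-dimethoxy-2-oxo-7-[(triisopropylsilyl)oxy]-2H-chromen-3-yl}-4a,5,8,8a-tetrahydro-2H-chromen-2-one
Product: 16 6,7-bis[(tert-butyldimethylsilyl)oxy]-3-{6,8-dimethoxy-2-oxo-7-[(triisopropylsilyl)oxy]-2H-chromen-3-yl}-2H-chromen-2-one, via dihydro diene 15 (not isolated)
Conditions: DDQ (2.3 equiv), 2,4,6-collidine, 1,4-dioxane, 60 °C
Reagents that add atoms: none
Why: Dehydrogenative aromatisation with a high-potential quinone, the standard way to turn cyclohexene Diels–Alder adducts into arenes: hydride abstraction from an allylic methylene next to the enediol ether and proton loss give diene 15, and a second, aromatisation-driven dehydrogenation removes the two ring-fusion hydrogens and with them both stereocentres; the hindered base buffers the acidic hydroquinone so that the silyl ethers stay on.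

Step 10
Reactants: 16 6,7-bis[(tert-butyldimethylsilyl)oxy]-3-{6,8-dimethoxy-2-oxo-7-[(triisopropylsilyl)oxy]-2H-chromen-3-yl}-2H-chromen-2-one
Product: 17 arteminorin C [6,7-dihydroxy-3-(7-hydroxy-6,8-dimethoxy-2-oxo-2H-chromen-3-yl)-2H-chromen-2-one]
Conditions: TBAF, AcOH, THF, 0 °C → rt
Reagents that add atoms: none
Why: Fluoride cleavage of three aryl silyl ethers (Si–F bond formation with phenoxide as leaving group); acetic acid buffering keeps the liberated catechol and the lactones away from basic, oxidising conditions, and the methyl ethers are inert.

## Compound list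

1 | 2,6-dimethoxyphenol (syringol) | COc1cccc(OC)c1O | starting material
2 | 1,3-dimethoxy-2-[(triisopropylsilyl)oxy]benzene | COc1cccc(OC)c1O[Si](C(C)C)(C(C)C)C(C)C | intermediate
3 | {2,4-dimethoxy-3-[(triisopropylsilyl)oxy]phenyl}lithium | [Li]c1ccc(OC)c(O[Si](C(C)C)(C(C)C)C(C)C)c1OC | intermediate (not isolated)
4 | dimethyl {2,4-dimethoxy-3-[(triisopropylsilyl)oxy]phenyl}boronate | COB(OC)c1ccc(OC)c(O[Si](C(C)C)(C(C)C)C(C)C)c1OC | intermediate (not isolated)
5 | 2,4-dimethoxy-3-[(triisopropylsilyl)oxy]phenol | COc1ccc(O)c(OC)c1O[Si](C(C)C)(C(C)C)C(C)C | intermediate
6 | 2-hydroxy-3,5-dimethoxy-4-[(triisopropylsilyl)oxy]benzaldehyde | COc1cc(C=O)c(O)c(OC)c1O[Si](C(C)C)(C(C)C)C(C)C | intermediate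
7 | ethyl 2-bromo-3-{2-hydroxy-3,5-dimethoxy-4-[(triisopropylsilyl)oxy]phenyl}prop-2-enoate (mixture of geometric isomers) | CCOC(=O)C(Br)=Cc1cc(OC)c(O[Si](C(C)C)(C(C)C)C(C)C)c(OC)c1O | intermediate (not isolated)
8 | 3-bromo-6,8-dimethoxy-7-[(triisopropylsilyl)oxy]-2H-chromen-2-one | COc1cc2cc(Br)c(=O)oc2c(OC)c1O[Si](C(C)C)(C(C)C)C(C)C | intermediate
9 | 3-bromo-2H-pyran-2-one | O=c1occcc1Br | starting material
10 | 3-(trimethylstannyl)-2H-pyran-2-one | C[Sn](C)(C)c1cccoc1=O | intermediate
11 | 3-{6,8-dimethoxy-2-oxo-7-[(triisopropylsilyl)oxy]-2H-chromen-3-yl}-2H-pyran-2-one | COc1cc2cc(-c3cccoc3=O)c(=O)oc2c(OC)c1O[Si](C(C)C)(C(C)C)C(C)C | intermediate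
12 | butane-2,3-dione | CC(=O)C(C)=O | starting material
13 | 2,3-bis[(tert-butyldimethylsilyl)oxy]buta-1,3-diene | C=C(O[Si](C)(C)C(C)(C)C)C(=C)O[Si](C)(C)C(C)(C)C | intermediate
14 | rac-(4aS,8aS)-6,7-bis[(tert-butyldimethylsilyl)oxy]-3-{6,8-dimethoxy-2-oxo-7-[(triisopropylsilyl)oxy]-2H-chromen-3-yl}-4a,5,8,8a-tetrahydro-2H-chromen-2-one (cis-fused, one enantiomer drawn) | COc1cc2cc(C3=C[C@@H]4CC(O[Si](C)(C)C(C)(C)C)=C(O[Si](C)(C)C(C)(C)C)C[C@@H]4OC3=O)c(=O)oc2c(OC)c1O[Si](C(C)C)(C(C)C)C(C)C | intermediate
15 | cis-6,7-bis[(tert-butyldimethylsilyl)oxy]-3-{6,8-dimethoxy-2-oxo-7-[(triisopropylsilyl)oxy]-2H-chromen-3-yl}-4a,8a-dihydro-2H-chromen-2-one (racemic, one enantiomer drawn) | COc1cc2cc(C3=C[C@@H]4C=C(O[Si](C)(C)C(C)(C)C)C(O[Si](C)(C)C(C)(C)C)=C[C@@H]4OC3=O)c(=O)oc2c(OC)c1O[Si](C(C)C)(C(C)C)C(C)C | intermediate (not isolated)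
16 | 6,7-bis[(tert-butyldimethylsilyl)oxy]-3-{6,8-dimethoxy-2-oxo-7-[(triisopropylsilyl)oxy]-2H-chromen-3-yl}-2H-chromen-2-one | COc1cc2cc(-c3cc4cc(O[Si](C)(C)C(C)(C)C)c(O[Si](C)(C)C(C)(C)C)cc4oc3=O)c(=O)oc2c(OC)c1O[Si](C(C)C)(C(C)C)C(C)C | intermediate
17 | arteminorin C | COc1cc2cc(-c3cc4cc(O)c(O)cc4oc3=O)c(=O)oc2c(OC)c1O | target

## Step count and risks

Total: 10 steps (steps 5 and 7 prepare the two partners). Longest linear sequence: 8 steps from syringol (steps 1, 2, 3, 4, 6, 8, 9, 10).

**Step 8 (key step, proposed new method).** The most likely failure is lack of conversion, because the C5=C6 bond of a 3-aryl pyranone is only moderately activated. Next comes the wrong periselectivity: addition of a silyl enol ether unit of 13 across C3 and C6 of the pyranone, followed by loss of carbon dioxide. Stepwise conjugate addition with silyl transfer is a third possibility.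
The fallback uses only known condensation chemistry; it sets out from aldehyde 6 and returns to the route at 17. Perkin condensation of 6 with succinic anhydride (Et3N, 130 °C) should give {6,8-dimethoxy-2-oxo-7-[(triisopropylsilyl)oxy]-2H-chromen-3-yl}acetic acid F1. Perkin–Oglialoro condensation of this acid with purchasable 2,4,5-trihydroxybenzaldehyde (Ac2O, Et3N, 110 °C) should close the primed coumarin and acetylate the catechol, giving 3-{6,8-dimethoxy-2-oxo-7-[(triisopropylsilyl)oxy]-2H-chromen-3-yl}-2-oxo-2H-chromene-6,7-diyl diacetate F2. Acid methanolysis (HCl, MeOH) should then give 6,7-dihydroxy-3-{6,8-dimethoxy-2-oxo-7-[(triisopropylsilyl)oxy]-2H-chromen-3-yl}-2H-chromen-2-one F3, and the conditions of step 10 convert this diol into 17.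

**Step 9.** The likely failure is loss of a silyl group from the oxocarbenium intermediate of the first dehydrogenation. That would expose a ketone β to the lactone oxygen, so that the ring aromatises by β-elimination of the carboxylate. Alternatively it would expose a free phenol that the quinone oxidises further.
The fallback leaves the hydride-abstraction manifold. From 14, heterogeneous dehydrogenation over Pd/C (mesitylene, 165 °C, argon sweep) should give 16 directly, without cationic intermediates. The route has no benzyl ether or other group sensitive to palladium on carbon. No new compound arises.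

**Step 4.** The likely failure is poor geometric selectivity of the olefination, so that the isomer of 7 with aryl and ester trans accumulates and equilibrates only slowly. Partial loss of bromine during the thermal stage is also possible.
The fallback sets out from 6 and returns at 8. Knoevenagel condensation of 6 with Meldrum's acid (piperidinium acetate, EtOH, reflux) should give 6,8-dimethoxy-2-oxo-7-[(triisopropylsilyl)oxy]-2H-chromene-3-carboxylic acid F4, and here ring closure does not depend on alkene geometry. Hunsdiecker-type bromodecarboxylation (NBS, LiOAc cat., MeCN–H2O) should then give 8. It remains to be seen whether ipso attack at the carboxyl-bearing C3 outruns bromination at C5.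

**Step 6.** The likely failure is slow transmetalation, since both partners are electron-poor. Protodestannylation and homocoupling of 10 would then take over.
The fallback reverses the polarity; it sets out from 8 and returns at 11. Miyaura borylation of 8 (bis(pinacolato)diboron, PdCl2(dppf), KOAc, dioxane, 80 °C) should give 6,8-dimethoxy-3-(4,4,5,5-tetramethyl-1,3,2-dioxaborolan-2-yl)-7-[(triisopropylsilyl)oxy]-2H-chromen-2-one F5. Suzuki–Miyaura coupling of this boronate with bromide 9 (Pd(PPh3)4, K3PO4, dioxane–H2O, 70 °C) should give 11.

## Further compounds

F1 | step 8 | {6,8-dimethoxy-2-oxo-7-[(triisopropylsilyl)oxy]-2H-chromen-3-yl}acetic acid | COc1cc2cc(CC(=O)O)c(=O)oc2c(OC)c1O[Si](C(C)C)(C(C)C)C(C)C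
F2 | step 8 | 3-{6,8-dimethoxy-2-oxo-7-[(triisopropylsilyl)oxy]-2H-chromen-3-yl}-2-oxo-2H-chromene-6,7-diyl diacetate | COc1cc2cc(-c3cc4cc(OC(C)=O)c(OC(C)=O)cc4oc3=O)c(=O)oc2c(OC)c1O[Si](C(C)C)(C(C)C)C(C)C
F3 | step 8 | 6,7-dihydroxy-3-{6,8-dimethoxy-2-oxo-7-[(triisopropylsilyl)oxy]-2H-chromen-3-yl}-2H-chromen-2-one | COc1cc2cc(-c3cc4cc(O)c(O)cc4oc3=O)c(=O)oc2c(OC)c1O[Si](C(C)C)(C(C)C)C(C)C
F0 | step 9 | none | none
F4 | step 4 | 6,8-dimethoxy-2-oxo-7-[(triisopropylsilyl)oxy]-2H-chromene-3-carboxylic acid | COc1cc2cc(C(=O)O)c(=O)oc2c(OC)c1O[Si](C(C)C)(C(C)C)C(C)C
F5 | step 6 | 6,8-dimethoxy-3-(4,4,5,5-tetramethyl-1,3,2-dioxaborolan-2-yl)-7-[(triisopropylsilyl)oxy]-2H-chromen-2-one | COc1cc2cc(B3OC(C)(C)C(C)(C)O3)c(=O)oc2c(OC)c1O[Si](C(C)C)(C(C)C)C(C)C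
A1 | alternative 1 | 6',7'-di-O-benzyl arteminorin C | COc1cc2cc(-c3cc4cc(OCc5ccccc5)c(OCc5ccccc5)cc4oc3=O)c(=O)oc2c(OC)c1O
A2 | alternative 1 | 2,4-dimethoxybenzene-1,3-diol | COc1ccc(O)c(OC)c1O
A3 | alternative 1 | ethyl 2-[6,7-bis(benzyloxy)-2-oxo-2H-chromen-3-yl]-3-oxopropanoate | CCOC(=O)C(C=O)c1cc2cc(OCc3ccccc3)c(OCc3ccccc3)cc2oc1=O
A4 | alternative 2 | 3',4'-dihydro-7,6',7'-tri-O-benzyl arteminorin C (racemic, one enantiomer drawn) | COc1cc2cc([C@@H]3Cc4cc(OCc5ccccc5)c(OCc5ccccc5)cc4OC3=O)c(=O)oc2c(OC)c1OCc1ccccc1
A5 | alternative 2 | 5,6-bis(benzyloxy)-2-[7-(benzyloxy)-6,8-dimethoxy-2-oxo-2H-chromen-3-yl]indan-1-one (racemic, one enantiomer drawn) | COc1cc2cc([C@@H]3Cc4cc(OCc5ccccc5)c(OCc5ccccc5)cc4C3=O)c(=O)oc2c(OC)c1OCc1ccccc1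
A6 | alternative 3 | 7,6',7'-tri-O-benzyl arteminorin C | COc1cc2cc(-c3cc4cc(OCc5ccccc5)c(OCc6ccccc6)cc4oc3=O)c(=O)oc2c(OC)c1OCc1ccccc1
A7 | alternative 3 | 4,5-bis(benzyloxy)-2-(trimethylsilyl)phenyl trifluoromethanesulfonate | C[Si](C)(C)c1cc(OCc2ccccc2)c(OCc2ccccc2)cc1OS(=O)(=O)C(F)(F)F
A8 | alternative 3 | methyl [7-(benzyloxy)-6,8-dimethoxy-2-oxo-2H-chromen-3-yl]acetate | COC(=O)Cc1cc2cc(OC)c(OCc3ccccc3)c(OC)c2oc1=O
A9 | alternative 3 | N,N-dimethylformamide | CN(C)C=O
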